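Assumption: the target SMILES has no stereocentres (the molecule is achiral), so "single enantiomer" imposes no stereochemical requirement and no step needs stereocontrol.

## Retrosynthetic overview

1. Disconnect the depside ester C(=O)–OAr: an A-ring acid (salicyl alcohol masked as an acetonide) plus a B-ring phenol (allyl β-orsellinate, free 4-OH).
2. Both rings come from one commercial arene, methyl 2,4-dihydroxy-3,6-dimethylbenzoate (atraric acid). The A ring needs 4-O-methylation and oxidation of its 3-CH3 to CH2OH; the B ring needs only ester exchange.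
3. Key new step: a phenol-tethered hydrosilyl ether directs Ir-catalysed silylation of the ortho benzylic C–H; Tamao oxidation then gives ArCH2OH.
4. No ring of the target is constructed, since both benzene rings are bought intact. The only rings formed are temporary: the benzoxasilole (step 3), then the benzodioxine acetonide (step 5).
5. Endgame: acyl chloride coupling at the B-ring 4-OH, Pd(0) deallylation, then mild aqueous acid to remove the acetonide.

## Route

**Step 1**
Reactants: 1, methyl 2,4-dihydroxy-3,6-dimethylbenzoate (atraric acid)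
Product: 2, methyl 2-hydroxy-4-methoxy-3,6-dimethylbenzoate
Conditions: MeI (1.1 equiv), K2CO3 (1.1 equiv), acetone, reflux
Reagents that add atoms: iodomethane, CI
Why: Williamson O-methylation is selective for the 4-OH because the 2-OH is locked in a hydrogen bond to the ester carbonyl and is flanked by two substituents.

**Step 2**
Reactants: 2, methyl 2-hydroxy-4-methoxy-3,6-dimethylbenzoate
Product: 3, methyl 2-[(diethylsilyl)oxy]-4-methoxy-3,6-dimethylbenzoate (aryl–O–SiHEt2 ether; used crude under N2)
Conditions: Et2SiHCl, Et3N, DMAP (cat.), CH2Cl2, 0 °C → rt; filter, concentrate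
Reagents that add atoms: chlorodiethylsilane, CC[SiH](Cl)CC
Why: Base-mediated O-silylation of the only free OH with a small chlorosilane installs the Si–H tether next to the 3-methyl group.

**Step 3 (key new step)**
Reactants: 3, methyl 2-[(diethylsilyl)oxy]-4-methoxy-3,6-dimethylbenzoate
Product: 4, methyl 2,2-diethyl-4-methoxy-6-methyl-2,3-dihydro-1,2-benzoxasilole-7-carboxylate (five-membered ring ArO–SiEt2–CH2–Ar)
Conditions: [Ir(cod)OMe]2 (2 mol %), 3,4,7,8-Me4phen (5 mol %), norbornene (1.5 equiv), THF, 100 °C, sealed tube
Reagents that add atoms: none (norbornene only accepts H2)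
Why: Proposed new method: Si–H oxidative addition gives a tethered Ir–silyl species, norbornene removes the hydride, and the metal is held over the 3-CH3 group, the only C–H within reach (the other ortho position carries the ester; the 6-CH3, OMe and C5–H cannot form a small ring), so cleavage of the weak primary benzylic C–H through a six-membered iridacycle and C–Si reductive elimination should close the oxasilole; the closest known reaction type is Ir-catalysed hydrosilyl-ether-directed dehydrogenative γ-C(sp3)–H silylation of aliphatic alcohols to oxasilolanes, not shown for phenol-tethered benzylic methyl groups of fully substituted salicylates.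

**Step 4**
Reactants: 4, methyl 2,2-diethyl-4-methoxy-6-methyl-2,3-dihydro-1,2-benzoxasilole-7-carboxylate
Product: 5, methyl 2-hydroxy-3-(hydroxymethyl)-4-methoxy-6-methylbenzoate
Conditions: 30% H2O2, KHCO3, KF, THF/MeOH (1:1), 50 °C; Na2S2O3 quench
Reagents that add atoms: hydrogen peroxide, OO (supplies the CH2OH oxygen)
Why: Tamao–Fleming oxidation converts the alkoxy-activated C–Si bond to C–OH and frees the phenol, while the hindered methyl ester survives bicarbonate.

**Step 5**
Reactants: 5, methyl 2-hydroxy-3-(hydroxymethyl)-4-methoxy-6-methylbenzoate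
Product: 6, methyl 5-methoxy-2,2,7-trimethyl-4H-1,3-benzodioxine-8-carboxylate (acetonide bridging the phenol O and the CH2O)
Conditions: Me2C(OMe)2, PPTS (cat.), acetone, rt; Et3N quench
Reagents that add atoms: 2,2-dimethoxypropane, COC(C)(C)OC
Why: Acid-catalysed transketalisation closes the six-membered salicyl-alcohol acetonide, masking both the phenol and the ionisable benzylic alcohol in one group.

**Step 6**
Reactants: 6, methyl 5-methoxy-2,2,7-trimethyl-4H-1,3-benzodioxine-8-carboxylate
Product: 7, 5-methoxy-2,2,7-trimethyl-4H-1,3-benzodioxine-8-carboxylic acid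
Conditions: KOH, DMSO/H2O (4:1), 90 °C; then citric acid to pH 4, 0 °C
Reagents that add atoms: potassium hydroxide/water, [K+].[OH-] and O (carboxyl OH oxygen)
Why: Forcing saponification in aqueous DMSO cleaves the di-ortho-substituted methyl ester, and the ketal and aryl methyl ether are inert to base.

**Step 7**
Reactants: 1, methyl 2,4-dihydroxy-3,6-dimethylbenzoate
Product: 8, 2,4-dihydroxy-3,6-dimethylbenzoic acid (β-orsellinic acid)
Conditions: conc. H2SO4, 0 °C → rt, 1 h; pour onto ice
Reagents that add atoms: water, O (carboxyl OH oxygen on quench)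
Why: Acylium-type (AAc1) hydrolysis suits hindered, electron-rich benzoates and avoids the hot aqueous conditions that decarboxylate orsellinic acids.

**Step 8**
Reactants: 8, 2,4-dihydroxy-3,6-dimethylbenzoic acid
Product: 9, prop-2-en-1-yl (allyl) 2,4-dihydroxy-3,6-dimethylbenzoate
Conditions: allyl bromide (1.05 equiv), KHCO3, DMF, rt
Reagents that add atoms: allyl bromide, C=CCBr
Why: Bicarbonate deprotonates only the carboxylic acid, so SN2 alkylation gives the allyl ester and leaves both phenols free.

**Step 9**
Reactants: 7, 5-methoxy-2,2,7-trimethyl-4H-1,3-benzodioxine-8-carboxylic acid; 9, allyl 2,4-dihydroxy-3,6-dimethylbenzoate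
Product: 10, allyl 2-hydroxy-4-[(5-methoxy-2,2,7-trimethyl-4H-1,3-benzodioxine-8-carbonyl)oxy]-3,6-dimethylbenzoate
Conditions: 7, 1-chloro-N,N,2-trimethylprop-1-en-1-amine (Ghosez reagent), CH2Cl2, 0 °C → rt; then 9, Et3N, DMAP (cat.), CH2Cl2, 0 °C → rt
Reagents that add atoms: none
Why: Neutral acid chloride formation spares the acetonide, and DMAP-catalysed acylation goes to the more acidic, unchelated 4-OH of 9 rather than the hydrogen-bonded, doubly flanked 2-OH.

**Step 10**
Reactants: 10, the allyl ester/acetonide depside
Product: 11, 2-hydroxy-4-[(5-methoxy-2,2,7-trimethyl-4H-1,3-benzodioxine-8-carbonyl)oxy]-3,6-dimethylbenzoic acid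
Conditions: Pd(PPh3)4 (5 mol %), PhSiH3 (2 equiv), CH2Cl2, rt
Reagents that add atoms: none
Why: Tsuji–Trost deallylation with a non-nucleophilic hydride scavenger frees the acid under neutral conditions without touching the depside ester or the ketal.

**Step 11**
Reactants: 11, the acetonide-protected depside acid
Product: 12, 3-α-hydroxybarbatic acid, i.e. 2-hydroxy-4-{[2-hydroxy-3-(hydroxymethyl)-4-methoxy-6-methylbenzoyl]oxy}-3,6-dimethylbenzoic acid
Conditions: 0.5 M aq. HCl/THF (1:3), 0 °C → rt, dilute (0.02 M)
Reagents that add atoms: none (the water oxygen leaves in acetone)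
Why: Aryl alkyl ketals hydrolyse under mild aqueous acid, and excess water at high dilution recaptures any benzylic cation as the alcohol, while the hindered depside ester is stable.

## Compound list

1 | methyl 2,4-dihydroxy-3,6-dimethylbenzoate (atraric acid) | COC(=O)c1c(C)cc(O)c(C)c1O | starting material
2 | methyl 2-hydroxy-4-methoxy-3,6-dimethylbenzoate | COC(=O)c1c(C)cc(OC)c(C)c1O | intermediate
3 | methyl 2-[(diethylsilyl)oxy]-4-methoxy-3,6-dimethylbenzoate | COC(=O)c1c(C)cc(OC)c(C)c1O[SiH](CC)CC | intermediate
4 | methyl 2,2-diethyl-4-methoxy-6-methyl-2,3-dihydro-1,2-benzoxasilole-7-carboxylate | COC(=O)c1c(C)cc(OC)c2C[Si](CC)(CC)Oc12 | intermediate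
5 | methyl 2-hydroxy-3-(hydroxymethyl)-4-methoxy-6-methylbenzoate | COC(=O)c1c(C)cc(OC)c(CO)c1O | intermediate
6 | methyl 5-methoxy-2,2,7-trimethyl-4H-1,3-benzodioxine-8-carboxylate | COC(=O)c1c(C)cc(OC)c2COC(C)(C)Oc12 | intermediate
7 | 5-methoxy-2,2,7-trimethyl-4H-1,3-benzodioxine-8-carboxylic acid | OC(=O)c1c(C)cc(OC)c2COC(C)(C)Oc12 | intermediate
8 | 2,4-dihydroxy-3,6-dimethylbenzoic acid (β-orsellinic acid) | OC(=O)c1c(C)cc(O)c(C)c1O | intermediate
9 | allyl 2,4-dihydroxy-3,6-dimethylbenzoate | C=CCOC(=O)c1c(C)cc(O)c(C)c1O | intermediate
10 | allyl 2-hydroxy-4-[(5-methoxy-2,2,7-trimethyl-4H-1,3-benzodioxine-8-carbonyl)oxy]-3,6-dimethylbenzoate | C=CCOC(=O)c1c(C)cc(OC(=O)c2c(C)cc(OC)c3COC(C)(C)Oc23)c(C)c1O | intermediate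
11 | 2-hydroxy-4-[(5-methoxy-2,2,7-trimethyl-4H-1,3-benzodioxine-8-carbonyl)oxy]-3,6-dimethylbenzoic acid | OC(=O)c1c(C)cc(OC(=O)c2c(C)cc(OC)c3COC(C)(C)Oc23)c(C)c1O | intermediate
12 | 3-α-hydroxybarbatic acid | COc1cc(C)c(C(=O)Oc2cc(C)c(C(=O)O)c(O)c2C)c(O)c1CO | target

## Summary

Total step count: 11.
Longest linear sequence: 9 steps (steps 1–6, then 9–11); the B-ring branch is steps 7–8.

Three steps most likely to fail:

1. **Step 3 (proposed new C–H silylation).** Risks are Ir-mediated hydrosilylation of the neighbouring ester by the tethered Si–H, or ArO–Si redistribution. Fallback with known chemistry: build the CH2OH carbon by C–C bond formation instead. Start the A ring from commercial methyl 2,4-dihydroxy-6-methylbenzoate, 4-O-methylate (MeI/K2CO3), formylate ortho to the phenol at C3 (TiCl4/Cl2CHOMe), and reduce with NaBH4 to reach compound 5; rejoin at step 5.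

2. **Step 9 (hindered acyl chloride esterification, 4-OH versus 2-OH).** Fallback: switch to the classical depside protocol at the aldehyde oxidation level. Oxidise 5 with MnO2 to the 3-formyl salicylate, saponify, and condense the free chelated o-hydroxy acid directly with 9 using DCC (or TFAA in toluene), with no phenol protection. Then reduce the aldehyde with NaBH4 and deallylate.

3. **Step 11 (acid unmasking of an ionisable o-hydroxybenzyl alcohol; risk of quinone-methide-type oligomerisation).** Fallback: change to a fluoride-labile endgame. Carry the A ring as its benzyl ester so the acid is freed by hydrogenolysis, protect the salicyl alcohol as the cyclic di-tert-butylsilylene (tBu2Si(OTf)2, 2,6-lutidine), and finish with buffered fluoride (TBAF/AcOH or HF·pyridine) after Pd(0) deallylation, so no benzylic cation is generated.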